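## Retrosynthetic overview

1. Feature: the biaryl bond joins C6' of flavanone ring B to C8 of flavone ring A. C8 lies between the oxygen-bearing carbons C7 and C8a, and C1' (next to C6') carries flavanone C2, so C2 can begin as a carboxyl carbon esterified with the oxygen that becomes flavone O1.
2. C6'–C8 is disconnected first: intramolecular palladium-catalysed direct arylation of an aryl 2-bromobenzoate closes a benzo[c]chromen-6-one (temporary lactone ring, formed first).
3. LiAlH4 opens the lactone to a benzylic alcohol (future C2) and a single phenol (future O1). Ortho-formylation next to that phenol, acetylide addition, oxidation and 6-endo closure build the flavone pyranone ring (second ring).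
4. The benzylic alcohol is oxidised to the aldehyde and condensed with a phloroacetophenone-derived tert-butyl β-ketoester. The flavanone pyranone ring (third ring) is closed last by catalytic asymmetric oxa-Michael addition with decarboxylation, which sets C2 as R.
5. Hydrogenolysis of all eight benzyl ethers ends the route.

Key step: step 3

Assumptions:
- The target defines only C2 (R, read from the SMILES); the biaryl axis is not assigned, so rotamers about the C6'–C8 bond are carried through as they form.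
- The quinine-derived thiourea is taken to give the 2R series and its quinidine-derived pseudo-enantiomer the 2S series; the sense is to be checked on a model aldehyde by CD before material is committed, and the pseudo-enantiomer used if the check demands it.
- Deprotonated or lithiated forms of numbered compounds (phenoxides, enolates, the lithium acetylide) count as salts of those compounds and carry no number.

## Route

Step 1
Reactants: 1 3,4-bis(benzyloxy)benzoic acid
Product: 2 4,5-bis(benzyloxy)-2-bromobenzoic acid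
Conditions: Br2 (1.1 equiv), NaOAc (1.5 equiv), AcOH, rt, dark
Reagents that add atoms: bromine, BrBr
Why: Electrophilic aromatic bromination should go para to the 3-benzyloxy group and ortho to the carboxyl, as with other 3,4-dialkoxybenzoic acids, while the NaOAc buffer keeps HBr away from the benzyl ethers.

Step 2
Reactants: 2 4,5-bis(benzyloxy)-2-bromobenzoic acid; 3 3,5-bis(benzyloxy)phenol
Product: 4 3,5-bis(benzyloxy)phenyl 4,5-bis(benzyloxy)-2-bromobenzoate
Conditions: DCC (1.1 equiv), DMAP (10 mol%), CH2Cl2, 0 °C to rt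
Reagents that add atoms: none
Why: Steglich esterification; DMAP-catalysed acyl transfer from the carbodiimide-activated acid couples the ortho-bromo acid to the phenol under neutral conditions that leave all benzyl ethers untouched.

Step 3
Reactants: 4 3,5-bis(benzyloxy)phenyl 4,5-bis(benzyloxy)-2-bromobenzoate
Product: 5 1,3,8,9-tetrakis(benzyloxy)-6H-benzo[c]chromen-6-one
Conditions: Pd(OAc)2 (10 mol%), PCy3·HBF4 (20 mol%), K2CO3 (2.5 equiv), PivOH (30 mol%), DMA, 130 °C, argon
Reagents that add atoms: none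
Why: Zerovalent palladium formed from Pd(OAc)2 and PCy3 inserts into the C–Br bond, the divalent arylpalladium is held over the phenoxy ring in the s-cis ester conformer, carbonate/pivalate-assisted concerted metalation–deprotonation at the ortho C–H gives a seven-membered diarylpalladacycle, and reductive elimination forms the C6'–C8 biaryl bond. The closest known reaction type is the palladium-catalysed intramolecular direct arylation of aryl 2-halobenzoates to 6H-benzo[c]chromen-6-ones (lactone-bridge biaryl synthesis). The one ring closed is the six-membered lactone (C6, O5, C4a, C10b, C10a, C6a), completed by aryl–aryl bond formation through reductive elimination and not by a polar exo or endo attack. No stereocenter is created, and the lactone bridge holds the biaryl near planarity, so no axial chirality arises at this stage. The step needs regioselectivity on the trioxygenated ring and chemoselectivity against ester cleavage: the tether reaches only the two C–H bonds ortho to the ester oxygen, which are equivalent in the 3,5-bis(benzyloxy)phenyl group, the C–H between two oxygens is the more acidic one for metalation, no benzyloxy group sits ortho to bromine so cyclisation onto a benzyl ring is excluded, and anhydrous carbonate in DMA limits ester cleavage.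

Step 4
Reactants: 5 1,3,8,9-tetrakis(benzyloxy)-6H-benzo[c]chromen-6-one
Product: 6 2-[4,5-bis(benzyloxy)-2-(hydroxymethyl)phenyl]-3,5-bis(benzyloxy)phenol
Conditions: LiAlH4 (2 equiv), THF, 0 °C to rt; aq. NaOH work-up
Reagents that add atoms: none
Why: Hydride reduction of the aryl lactone gives the primary benzylic alcohol (future flavanone C2) and frees the one phenol (future flavone O1), with benzyl ethers inert.

Step 5
Reactants: 6 2-[4,5-bis(benzyloxy)-2-(hydroxymethyl)phenyl]-3,5-bis(benzyloxy)phenol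
Product: 7 3,5-bis(benzyloxy)-2-[4,5-bis(benzyloxy)-2-(tert-butyldimethylsilyloxymethyl)phenyl]phenol
Conditions: TBSCl (1.05 equiv), imidazole (2 equiv), CH2Cl2, 0 °C
Reagents that add atoms: tert-butyldimethylsilyl chloride, CC(C)(C)[Si](C)(C)Cl
Why: Chemoselective silylation; the unhindered primary alcohol should react far faster than the phenol flanked by the aryl group (as with 2-hydroxybenzyl alcohols), masking the ionisable benzylic position so that it cannot close onto the phenol.

Step 6
Reactants: 7 3,5-bis(benzyloxy)-2-[4,5-bis(benzyloxy)-2-(tert-butyldimethylsilyloxymethyl)phenyl]phenol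
Product: 8 4,6-bis(benzyloxy)-3-[4,5-bis(benzyloxy)-2-(tert-butyldimethylsilyloxymethyl)phenyl]-2-hydroxybenzaldehyde
Conditions: MgCl2 (2 equiv), Et3N (4 equiv), (CH2O)n (6 equiv), MeCN, reflux; aq. NH4Cl work-up
Reagents that add atoms: formaldehyde (from paraformaldehyde), C=O
Why: Magnesium-mediated ortho-formylation (Casnati–Skattebøl); formaldehyde is delivered inside the magnesium phenoxide chelate only ortho to the free OH, the one open ortho position is the future C4a (the carbon between the two benzyloxy groups is not reached), and a second formaldehyde oxidises the hydroxymethyl stage by hydride transfer.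

Step 7
Reactants: 9 3,4-bis(benzyloxy)benzaldehyde
Product: 10 1,2-bis(benzyloxy)-4-ethynylbenzene
Conditions: dimethyl (1-diazo-2-oxopropyl)phosphonate (1.3 equiv), K2CO3 (2 equiv), MeOH/THF, rt
Reagents that add atoms: dimethyl (1-diazo-2-oxopropyl)phosphonate, CC(=O)C(=[N+]=[N-])P(=O)(OC)OC
Why: Ohira–Bestmann (Seyferth–Gilbert) homologation converts the aryl aldehyde into the terminal alkyne under mild base that benzyl ethers tolerate.

Step 8
Reactants: 8 4,6-bis(benzyloxy)-3-[4,5-bis(benzyloxy)-2-(tert-butyldimethylsilyloxymethyl)phenyl]-2-hydroxybenzaldehyde; 10 1,2-bis(benzyloxy)-4-ethynylbenzene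
Product: 11 1-{4,6-bis(benzyloxy)-3-[4,5-bis(benzyloxy)-2-(tert-butyldimethylsilyloxymethyl)phenyl]-2-hydroxyphenyl}-3-[3,4-bis(benzyloxy)phenyl]prop-2-yn-1-ol (racemic at the carbinol carbon; used without chromatography)
Conditions: 8, LiN(SiMe3)2 (1.0 equiv), THF, −78 °C; then lithium acetylide from 10 (1.5 equiv) and n-BuLi (1.5 equiv), −78 to 0 °C; pH 7 buffer
Reagents that add atoms: none
Why: 1,2-Addition of a lithium acetylide to the aldehyde after prior deprotonation of the phenol (so that no acetylide is spent as base); the carbinol stereocenter forms without control and is erased in step 9.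

Step 9
Reactants: 11 the propargylic alcohol of step 8
Product: 12 1-{4,6-bis(benzyloxy)-3-[4,5-bis(benzyloxy)-2-(tert-butyldimethylsilyloxymethyl)phenyl]-2-hydroxyphenyl}-3-[3,4-bis(benzyloxy)phenyl]prop-2-yn-1-one
Conditions: activated MnO2 (15 equiv), CH2Cl2, rt
Reagents that add atoms: none
Why: MnO2 oxidation of a doubly activated (benzylic and propargylic) alcohol to the ynone should be fast and leave silyl and benzyl ethers alone.

Step 10
Reactants: 12 the ortho-hydroxyaryl ynone of step 9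
Product: 13 5,7-bis(benzyloxy)-2-[3,4-bis(benzyloxy)phenyl]-8-[4,5-bis(benzyloxy)-2-(tert-butyldimethylsilyloxymethyl)phenyl]-4H-chromen-4-one
Conditions: DMAP (20 mol%), DMF, rt to 40 °C
Reagents that add atoms: none
Why: Nucleophile-catalysed 6-endo oxa-Michael cyclisation of an ortho-hydroxyaryl ynone; DMAP adds to the β-carbon and the phenol displaces it at that same carbon, which closes the pyranone and avoids the 5-exo aurone.

Step 11
Reactants: 13 the silyl-protected flavone of step 10
Product: 14 5,7-bis(benzyloxy)-2-[3,4-bis(benzyloxy)phenyl]-8-[4,5-bis(benzyloxy)-2-(hydroxymethyl)phenyl]-4H-chromen-4-one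
Conditions: Bu4NF (1.2 equiv), THF, 0 °C to rt
Reagents that add atoms: none
Why: Fluoride-driven desilylation of the primary silyl ether; the flavone and the aryl benzyl ethers are inert to fluoride.

Step 12
Reactants: 14 the flavone benzylic alcohol of step 11
Product: 15 4,5-bis(benzyloxy)-2-{5,7-bis(benzyloxy)-2-[3,4-bis(benzyloxy)phenyl]-4-oxo-4H-chromen-8-yl}benzaldehyde
Conditions: activated MnO2 (15 equiv), CH2Cl2, rt
Reagents that add atoms: none
Why: MnO2 oxidation of an electron-rich benzylic alcohol stops cleanly at the aldehyde.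

Step 13
Reactants: 16 2,4,6-trihydroxyacetophenone
Product: 17 1-[2,4-bis(benzyloxy)-6-hydroxyphenyl]ethanone
Conditions: BnBr (2.1 equiv), K2CO3 (2.2 equiv), DMF, rt
Reagents that add atoms: benzyl bromide, BrCc1ccccc1
Why: Williamson etherification; once one ortho hydroxyl is benzylated the remaining one is locked in a hydrogen bond to the ketone and is the least reactive, so two equivalents of BnBr should leave it free.

Step 14
Reactants: 17 1-[2,4-bis(benzyloxy)-6-hydroxyphenyl]ethanone
Product: 18 tert-butyl 3-[2,4-bis(benzyloxy)-6-hydroxyphenyl]-3-oxopropanoate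
Conditions: LiN(SiMe3)2 (3.3 equiv), THF, −78 °C; Boc2O (1.1 equiv), −78 to 0 °C; cold dilute HCl
Reagents that add atoms: di-tert-butyl dicarbonate, CC(C)(C)OC(=O)OC(=O)OC(C)(C)C
Why: Claisen-type C-acylation of the phenoxide/enolate dianion with Boc2O; any aryl carbonate formed on oxygen would relay the acyl group to carbon by Baker–Venkataraman-type O-to-C transfer, and the third equivalent of base stores the product as its enolate.

Step 15
Reactants: 15 the flavone-bearing benzaldehyde of step 12; 18 tert-butyl 3-[2,4-bis(benzyloxy)-6-hydroxyphenyl]-3-oxopropanoate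
Product: 19 tert-butyl 2-[2,4-bis(benzyloxy)-6-hydroxybenzoyl]-3-(4,5-bis(benzyloxy)-2-{5,7-bis(benzyloxy)-2-[3,4-bis(benzyloxy)phenyl]-4-oxo-4H-chromen-8-yl}phenyl)prop-2-enoate (E/Z mixture)
Conditions: piperidine (20 mol%), AcOH (20 mol%), 4 Å molecular sieves, toluene, rt
Reagents that add atoms: none
Why: Knoevenagel condensation under piperidinium acetate catalysis gives the activated chalcone (alkylidene β-ketoester) without the hydroxide that could open the flavone; both alkene isomers feed the same cyclisation.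

Step 16
Reactants: 19 the alkylidene β-ketoester of step 15
Product: 22 (2R)-5,7-bis(benzyloxy)-2-(4,5-bis(benzyloxy)-2-{5,7-bis(benzyloxy)-2-[3,4-bis(benzyloxy)phenyl]-4-oxo-4H-chromen-8-yl}phenyl)chroman-4-one, via tert-butyl (2R)-chromanone-3-carboxylate 20 (not isolated), via (2R)-chromanone-3-carboxylic acid 21 (not isolated)
Conditions: quinine-derived thiourea [1-(3,5-bis(trifluoromethyl)phenyl)-3-(9-deoxy-epi-quinin-9-yl)thiourea] (10 mol%), toluene, −25 °C; then p-TsOH·H2O (0.5 equiv), 80 °C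
Reagents that add atoms: none
Why: Catalytic asymmetric intramolecular oxa-Michael addition followed by acid-mediated tert-butyl ester cleavage and decarboxylation; the thiourea binds the β-ketoester by two hydrogen bonds while the quinuclidine nitrogen delivers the phenol to one face of the alkylidene, which sets C2 as R, and the C3 centre is lost on decarboxylation.

Step 17
Reactants: 22 the (2R)-octabenzyl ether of step 16
Product: 23 (2R)-2-{2-[2-(3,4-dihydroxyphenyl)-5,7-dihydroxy-4-oxo-4H-chromen-8-yl]-4,5-dihydroxyphenyl}-5,7-dihydroxychroman-4-one (target)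
Conditions: H2 (1 atm), 10% Pd/C, THF/MeOH, rt, stopped at full debenzylation
Reagents that add atoms: none
Why: Catalytic hydrogenolysis cleaves the eight aryl benzyl ethers under neutral conditions in which C2 cannot epimerise, and the flavone enone and the flavanone are expected to react more slowly than the benzyl ethers.

## Compound list

1 | 3,4-bis(benzyloxy)benzoic acid | O=C(O)c1ccc(OCc2ccccc2)c(OCc2ccccc2)c1 | starting material
2 | 4,5-bis(benzyloxy)-2-bromobenzoic acid | O=C(O)c1cc(OCc2ccccc2)c(OCc2ccccc2)cc1Br | intermediate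
3 | 3,5-bis(benzyloxy)phenol | Oc1cc(OCc2ccccc2)cc(OCc2ccccc2)c1 | starting material
4 | 3,5-bis(benzyloxy)phenyl 4,5-bis(benzyloxy)-2-bromobenzoate | O=C(Oc1cc(OCc2ccccc2)cc(OCc2ccccc2)c1)c1cc(OCc2ccccc2)c(OCc2ccccc2)cc1Br | intermediate
5 | 1,3,8,9-tetrakis(benzyloxy)-6H-benzo[c]chromen-6-one | O=C1Oc2cc(OCc3ccccc3)cc(OCc3ccccc3)c2-c2cc(OCc3ccccc3)c(OCc3ccccc3)cc21 | intermediate
6 | 2-[4,5-bis(benzyloxy)-2-(hydroxymethyl)phenyl]-3,5-bis(benzyloxy)phenol | OCc1cc(OCc2ccccc2)c(OCc2ccccc2)cc1-c1c(O)cc(OCc2ccccc2)cc1OCc1ccccc1 | intermediate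
7 | 3,5-bis(benzyloxy)-2-[4,5-bis(benzyloxy)-2-(tert-butyldimethylsilyloxymethyl)phenyl]phenol | CC(C)(C)[Si](C)(C)OCc1cc(OCc2ccccc2)c(OCc2ccccc2)cc1-c1c(O)cc(OCc2ccccc2)cc1OCc1ccccc1 | intermediate
8 | 4,6-bis(benzyloxy)-3-[4,5-bis(benzyloxy)-2-(tert-butyldimethylsilyloxymethyl)phenyl]-2-hydroxybenzaldehyde | CC(C)(C)[Si](C)(C)OCc1cc(OCc2ccccc2)c(OCc2ccccc2)cc1-c1c(O)c(C=O)c(OCc2ccccc2)cc1OCc1ccccc1 | intermediate
9 | 3,4-bis(benzyloxy)benzaldehyde | O=Cc1ccc(OCc2ccccc2)c(OCc2ccccc2)c1 | starting material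
10 | 1,2-bis(benzyloxy)-4-ethynylbenzene | C#Cc1ccc(OCc2ccccc2)c(OCc2ccccc2)c1 | intermediate
11 | 1-{4,6-bis(benzyloxy)-3-[4,5-bis(benzyloxy)-2-(tert-butyldimethylsilyloxymethyl)phenyl]-2-hydroxyphenyl}-3-[3,4-bis(benzyloxy)phenyl]prop-2-yn-1-ol (racemic) | CC(C)(C)[Si](C)(C)OCc1cc(OCc2ccccc2)c(OCc2ccccc2)cc1-c1c(O)c(C(O)C#Cc2ccc(OCc3ccccc3)c(OCc3ccccc3)c2)c(OCc2ccccc2)cc1OCc1ccccc1 | intermediate
12 | 1-{4,6-bis(benzyloxy)-3-[4,5-bis(benzyloxy)-2-(tert-butyldimethylsilyloxymethyl)phenyl]-2-hydroxyphenyl}-3-[3,4-bis(benzyloxy)phenyl]prop-2-yn-1-one | CC(C)(C)[Si](C)(C)OCc1cc(OCc2ccccc2)c(OCc2ccccc2)cc1-c1c(O)c(C(=O)C#Cc2ccc(OCc3ccccc3)c(OCc3ccccc3)c2)c(OCc2ccccc2)cc1OCc1ccccc1 | intermediate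
13 | 5,7-bis(benzyloxy)-2-[3,4-bis(benzyloxy)phenyl]-8-[4,5-bis(benzyloxy)-2-(tert-butyldimethylsilyloxymethyl)phenyl]-4H-chromen-4-one | CC(C)(C)[Si](C)(C)OCc1cc(OCc2ccccc2)c(OCc2ccccc2)cc1-c1c(OCc2ccccc2)cc(OCc2ccccc2)c2c(=O)cc(-c3ccc(OCc4ccccc4)c(OCc4ccccc4)c3)oc12 | intermediate
14 | 5,7-bis(benzyloxy)-2-[3,4-bis(benzyloxy)phenyl]-8-[4,5-bis(benzyloxy)-2-(hydroxymethyl)phenyl]-4H-chromen-4-one | OCc1cc(OCc2ccccc2)c(OCc2ccccc2)cc1-c1c(OCc2ccccc2)cc(OCc2ccccc2)c2c(=O)cc(-c3ccc(OCc4ccccc4)c(OCc4ccccc4)c3)oc12 | intermediate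
15 | 4,5-bis(benzyloxy)-2-{5,7-bis(benzyloxy)-2-[3,4-bis(benzyloxy)phenyl]-4-oxo-4H-chromen-8-yl}benzaldehyde | O=Cc1cc(OCc2ccccc2)c(OCc2ccccc2)cc1-c1c(OCc2ccccc2)cc(OCc2ccccc2)c2c(=O)cc(-c3ccc(OCc4ccccc4)c(OCc4ccccc4)c3)oc12 | intermediate
16 | 2,4,6-trihydroxyacetophenone | CC(=O)c1c(O)cc(O)cc1O | starting material
17 | 1-[2,4-bis(benzyloxy)-6-hydroxyphenyl]ethanone | CC(=O)c1c(O)cc(OCc2ccccc2)cc1OCc1ccccc1 | intermediate
18 | tert-butyl 3-[2,4-bis(benzyloxy)-6-hydroxyphenyl]-3-oxopropanoate | CC(C)(C)OC(=O)CC(=O)c1c(O)cc(OCc2ccccc2)cc1OCc1ccccc1 | intermediate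
19 | tert-butyl 2-[2,4-bis(benzyloxy)-6-hydroxybenzoyl]-3-(4,5-bis(benzyloxy)-2-{5,7-bis(benzyloxy)-2-[3,4-bis(benzyloxy)phenyl]-4-oxo-4H-chromen-8-yl}phenyl)prop-2-enoate (E/Z mixture) | CC(C)(C)OC(=O)C(=Cc1cc(OCc2ccccc2)c(OCc2ccccc2)cc1-c1c(OCc2ccccc2)cc(OCc2ccccc2)c2c(=O)cc(-c3ccc(OCc4ccccc4)c(OCc4ccccc4)c3)oc12)C(=O)c1c(O)cc(OCc2ccccc2)cc1OCc1ccccc1 | intermediate
20 | tert-butyl (2R)-5,7-bis(benzyloxy)-2-(4,5-bis(benzyloxy)-2-{5,7-bis(benzyloxy)-2-[3,4-bis(benzyloxy)phenyl]-4-oxo-4H-chromen-8-yl}phenyl)-4-oxochromane-3-carboxylate (C3 epimers and enol) | O=C1C(C(=O)OC(C)(C)C)[C@H](c2cc(OCc3ccccc3)c(OCc3ccccc3)cc2-c2c(OCc3ccccc3)cc(OCc3ccccc3)c3c(=O)cc(-c4ccc(OCc5ccccc5)c(OCc5ccccc5)c4)oc23)Oc2cc(OCc3ccccc3)cc(OCc3ccccc3)c21 | intermediate (not isolated)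
21 | (2R)-5,7-bis(benzyloxy)-2-(4,5-bis(benzyloxy)-2-{5,7-bis(benzyloxy)-2-[3,4-bis(benzyloxy)phenyl]-4-oxo-4H-chromen-8-yl}phenyl)-4-oxochromane-3-carboxylic acid | O=C1C(C(=O)O)[C@H](c2cc(OCc3ccccc3)c(OCc3ccccc3)cc2-c2c(OCc3ccccc3)cc(OCc3ccccc3)c3c(=O)cc(-c4ccc(OCc5ccccc5)c(OCc5ccccc5)c4)oc23)Oc2cc(OCc3ccccc3)cc(OCc3ccccc3)c21 | intermediate (not isolated)
22 | (2R)-5,7-bis(benzyloxy)-2-(4,5-bis(benzyloxy)-2-{5,7-bis(benzyloxy)-2-[3,4-bis(benzyloxy)phenyl]-4-oxo-4H-chromen-8-yl}phenyl)chroman-4-one | O=C1C[C@H](c2cc(OCc3ccccc3)c(OCc3ccccc3)cc2-c2c(OCc3ccccc3)cc(OCc3ccccc3)c3c(=O)cc(-c4ccc(OCc5ccccc5)c(OCc5ccccc5)c4)oc23)Oc2cc(OCc3ccccc3)cc(OCc3ccccc3)c21 | intermediate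
23 | (2R)-2-{2-[2-(3,4-dihydroxyphenyl)-5,7-dihydroxy-4-oxo-4H-chromen-8-yl]-4,5-dihydroxyphenyl}-5,7-dihydroxychroman-4-one | O=C1C[C@H](c2cc(O)c(O)cc2-c2c(O)cc(O)c3c(=O)cc(-c4ccc(O)c(O)c4)oc23)Oc2cc(O)cc(O)c21 | target

## Step count and risks

Total step count: 17. Longest linear sequence: 14 steps (1, 2, 3, 4, 5, 6, 8, 9, 10, 11, 12, 15, 16, 17).

Steps most likely to fail:

1. Step 3. Cleavage of the aryl ester by carbonate and protodebromination may outpace cyclisation, because the ester must first reach its less populated s-cis conformer and the C–H bond to be metalated is flanked by two substituents. The fallback sets out from 2 and returns at 5 by a copper-mediated Hurtley coupling. Compound 2 is heated with phloroglucinol, NaOH and catalytic CuSO4 in water; C-arylation of the phloroglucinol anion and lactonisation on acidification should give 8,9-bis(benzyloxy)-1,3-dihydroxy-6H-benzo[c]chromen-6-one F1. The three positions of phloroglucinol are equivalent, so regiochemistry is again fixed by symmetry. Benzylation of the two phenols (BnBr, K2CO3, DMF) returns 5.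

2. Step 16. Background ring closure without the catalyst, weak facial discrimination next to the bulky ortho-aryl group, or acid-induced ring opening and reclosure during decarboxylation may erode the enantiomeric purity at C2. The fallback sets out from 15 (with 17) and returns at 22. Claisen–Schmidt condensation of 15 with 17 (KOH, EtOH/THF, rt) should give (E)-1-[2,4-bis(benzyloxy)-6-hydroxyphenyl]-3-(4,5-bis(benzyloxy)-2-{5,7-bis(benzyloxy)-2-[3,4-bis(benzyloxy)phenyl]-4-oxo-4H-chromen-8-yl}phenyl)prop-2-en-1-one F2. NaOAc in refluxing EtOH closes it to the racemic flavanone, rac-5,7-bis(benzyloxy)-2-(4,5-bis(benzyloxy)-2-{5,7-bis(benzyloxy)-2-[3,4-bis(benzyloxy)phenyl]-4-oxo-4H-chromen-8-yl}phenyl)chroman-4-one F3. Kinetic resolution by asymmetric transfer hydrogenation follows (RhCl(Cp*)(TsDPEN), a trivalent rhodium complex, HCO2H/Et3N, EtOAc), with the ligand enantiomer chosen so that the 2S ketone is reduced to the cis alcohol (2S,4S)-5,7-bis(benzyloxy)-2-(4,5-bis(benzyloxy)-2-{5,7-bis(benzyloxy)-2-[3,4-bis(benzyloxy)phenyl]-4-oxo-4H-chromen-8-yl}phenyl)chroman-4-ol F4. The unreduced 2R ketone 22 is separated by chromatography.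

3. Step 17. Over-reduction (saturation of the flavone C2–C3 bond, hydrogenolytic opening of the benzylic C2–O1 bond of the flavanone) or stalling at partly debenzylated, poorly soluble stages may spoil the last step. The fallback goes from 22 straight to 23 by non-reductive debenzylation with BCl3 and pentamethylbenzene as benzyl-cation scavenger in CH2Cl2 at −78 °C, quenched cold with MeOH. No new compound is made on the way (F0).

## Further compounds

F1 | step 3 | 8,9-bis(benzyloxy)-1,3-dihydroxy-6H-benzo[c]chromen-6-one | O=C1Oc2cc(O)cc(O)c2-c2cc(OCc3ccccc3)c(OCc3ccccc3)cc21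
F2 | step 16 | (E)-1-[2,4-bis(benzyloxy)-6-hydroxyphenyl]-3-(4,5-bis(benzyloxy)-2-{5,7-bis(benzyloxy)-2-[3,4-bis(benzyloxy)phenyl]-4-oxo-4H-chromen-8-yl}phenyl)prop-2-en-1-one | O=C(/C=C/c1cc(OCc2ccccc2)c(OCc2ccccc2)cc1-c1c(OCc2ccccc2)cc(OCc2ccccc2)c2c(=O)cc(-c3ccc(OCc4ccccc4)c(OCc4ccccc4)c3)oc12)c1c(O)cc(OCc2ccccc2)cc1OCc1ccccc1
F3 | step 16 | rac-5,7-bis(benzyloxy)-2-(4,5-bis(benzyloxy)-2-{5,7-bis(benzyloxy)-2-[3,4-bis(benzyloxy)phenyl]-4-oxo-4H-chromen-8-yl}phenyl)chroman-4-one | O=C1CC(c2cc(OCc3ccccc3)c(OCc3ccccc3)cc2-c2c(OCc3ccccc3)cc(OCc3ccccc3)c3c(=O)cc(-c4ccc(OCc5ccccc5)c(OCc5ccccc5)c4)oc23)Oc2cc(OCc3ccccc3)cc(OCc3ccccc3)c21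
F4 | step 16 | (2S,4S)-5,7-bis(benzyloxy)-2-(4,5-bis(benzyloxy)-2-{5,7-bis(benzyloxy)-2-[3,4-bis(benzyloxy)phenyl]-4-oxo-4H-chromen-8-yl}phenyl)chroman-4-ol | O[C@H]1C[C@@H](c2cc(OCc3ccccc3)c(OCc3ccccc3)cc2-c2c(OCc3ccccc3)cc(OCc3ccccc3)c3c(=O)cc(-c4ccc(OCc5ccccc5)c(OCc5ccccc5)c4)oc23)Oc2cc(OCc3ccccc3)cc(OCc3ccccc3)c21
F0 | step 17 | none | none
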